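**Retrosynthetic overview**
- Target ⇐ C18 primary alcohol (oxidation, methylation, desilylation) ⇐ 3,18-diol, by radical removal of the C3 oxygen through a cyclic thionocarbonate.
- Decalin ⇐ acyclic (2R,3R)-epoxy alcohol in one Ti(III) radical cascade: ring A (C4–C5) first, then ring B (C10–C9), ended by loss of a C17 hydrogen to give the 8(17)-alkene. The single epoxide stereocentre relays to C4, C5, C9 and C10.
- Epoxy alcohol ⇐ E-allylic alcohol (Sharpless epoxidation, D-tartrate) ⇐ allylic oxidation of the terminal E-methyl group.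
- C13 carbinol, finished before the cyclisation so that no alkene sits in a 5-hexenyl relation to the C8 radical ⇐ 2-methylene alcohol by Sharpless epoxidation (L-tartrate) and sulfonium-ylide one-carbon homologation.
- C19 chain ⇐ (2E,6E)-farnesyl bromide + methallyl alcohol dianion.

Assumption: the SMILES is read as (4S,5S,9R,10S,13R), an ent-labdane whose C4 ester is equatorial (C18, trans to the C10 methyl). Labdane numbering is used for the cyclised compounds and for the chain carbons that become them.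

**Step 1**
Reactants: 1 (2E,6E)-farnesyl bromide; 2 methallyl alcohol
Product: 4 (5E,9E)-6,10,14-trimethyl-2-methylidenepentadeca-5,9,13-trien-1-ol, via dilithiated methallyl alcohol 3 (not isolated)
Conditions: 2, n-BuLi (2.2 equiv), TMEDA, Et2O, 0 °C → rt; then 1, THF, −78 → 0 °C; H2O
Reagents that add atoms: none
Why: C-alkylation of the methallyl alcohol dianion (SN2 at the primary allylic bromide) joins the two pieces, keeps both E-alkenes and creates no stereocentre.

**Step 2**
Reactants: 4
Product: 6 tert-butyldimethylsilyl ether of [(2S)-2-[(3E,7E)-4,8,12-trimethyltrideca-3,7,11-trienyl]oxiran-2-yl]methanol, via (S)-epoxy alcohol 5 (not isolated)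
Conditions: Ti(OiPr)4 (10 mol %), L-(+)-DET (12 mol %), t-BuOOH (decane), 4 Å MS, CH2Cl2, −20 °C; then TBSCl, imidazole, 0 °C → rt
Reagents that add atoms: tert-butyl hydroperoxide, CC(C)(C)OO; tert-butyldimethylsilyl chloride, CC(C)(C)[Si](C)(C)Cl
Why: Katsuki–Sharpless asymmetric epoxidation touches only the titanium-bound allylic alcohol, L-(+)-tartrate gives the (S)-2,2-disubstituted glycidol (the sense known for methallyl alcohol), and in-situ silylation protects the primary hydroxyl.

**Step 3**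
Reactants: 6
Product: 7 (2R,5E,9E)-1-(tert-butyldimethylsilyloxy)-2-ethenyl-6,10,14-trimethylpentadeca-5,9,13-trien-2-ol
Conditions: Me3S+ I− (3 equiv), n-BuLi (2.9 equiv), THF, −10 °C → rt; H2O
Reagents that add atoms: trimethylsulfonium iodide, C[S+](C)C.[I-]
Why: Dimethylsulfonium methylide opens the epoxide at its CH2 and a second ylide equivalent eliminates dimethyl sulfide (epoxide-to-allylic-alcohol one-carbon homologation); C13 is not touched, so the tertiary vinyl carbinol keeps the epoxidation-derived configuration (R by CIP).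

**Step 4**
Reactants: 7
Product: 8 (2E,6E,10E,14R)-15-(tert-butyldimethylsilyloxy)-14-ethenyl-2,6,10-trimethylpentadeca-2,6,10-triene-1,14-diol
Conditions: SeO2 (0.3 equiv), t-BuOOH (3 equiv), salicylic acid (0.1 equiv), CH2Cl2, rt
Reagents that add atoms: tert-butyl hydroperoxide, CC(C)(C)OO
Why: Sharpless–Umbreit catalytic SeO2 allylic oxidation (ene reaction, then [2,3]-shift) hydroxylates the E-methyl of the terminal trisubstituted alkene, giving the E-allylic alcohol whose CH2OH becomes C18.

**Step 5**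
Reactants: 8
Product: 9 [(2R,3R)-3-[(3E,7E,11R)-12-(tert-butyldimethylsilyloxy)-11-ethenyl-11-hydroxy-3,7-dimethyldodeca-3,7-dienyl]-2-methyloxiran-2-yl]methanol
Conditions: Ti(OiPr)4 (10 mol %), D-(−)-DET (12 mol %), t-BuOOH (decane), 4 Å MS, CH2Cl2, −20 °C
Reagents that add atoms: tert-butyl hydroperoxide, CC(C)(C)OO
Why: Katsuki–Sharpless epoxidation of the primary E-allylic alcohol with D-(−)-tartrate gives the (2R,3R)-epoxide under reagent control; the tertiary allylic alcohol at C13 is too slow a substrate to compete.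

**Step 6**
Reactants: 9
Product: 10 (3R,4S,5S,9R,10S,13R)-16-(tert-butyldimethylsilyloxy)-ent-labda-8(17),14-diene-3,13,18-triol
Conditions: Cp2TiCl2 (2.2 equiv), Mn dust (8 equiv), THF, rt, Cp2TiCl solution added slowly to 9 (0.01 M); 1 M HCl work-up
Reagents that add atoms: none
Why: Nugent–RajanBabu Ti(III) epoxide homolysis gives the tertiary C4 radical, which closes 6-endo/6-endo through a chair–chair fold (Barrero–Cuerva epoxypolyene cyclisation) with the C3–OTi group equatorial, so (3R) sets 5S, 9R and 10S; the larger CH2OH is predicted to take the pseudo-equatorial site at C4 (4S, minor C4 epimer removed by chromatography), and trapping of the C8 radical by Cp2TiCl followed by β-hydride loss from C17 gives the exocyclic alkene.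

**Step 7**
Reactants: 10
Product: 11 cyclic 3,18-thionocarbonate (1,3-dioxane-2-thione) of 10
Conditions: 1,1′-thiocarbonyldiimidazole (1.5 equiv), DMAP (cat.), PhMe, 80 °C
Reagents that add atoms: 1,1′-thiocarbonyldiimidazole, S=C(n1ccnc1)n1ccnc1
Why: The equatorial 3-OH and the equatorial C18 hydroxymethyl form a six-membered cyclic thionocarbonate by double acyl transfer, while the hindered tertiary C13–OH does not react.

**Step 8**
Reactants: 11
Product: 13 (4S,5S,9R,10S,13R)-16-(tert-butyldimethylsilyloxy)-ent-labda-8(17),14-diene-13,18-diol, via stannyl thiocarbonate 12 (not isolated)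
Conditions: Bu3SnH (2 equiv), AIBN (cat.), PhMe, 110 °C; then K2CO3 (cat.), MeOH, rt
Reagents that add atoms: none
Why: Barton-type radical deoxygenation of a cyclic thionocarbonate fragments toward the more stable secondary C3 radical, which is reduced to CH2, and methanolysis of the remaining primary thiocarbonate frees the C18 alcohol; no stereocentre is affected.

**Step 9**
Reactants: 13
Product: 14 (4S,5S,9R,10S,13R)-16-(tert-butyldimethylsilyloxy)-13-hydroxy-ent-labda-8(17),14-dien-18-oic acid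
Conditions: AZADO (5 mol %), PhI(OAc)2 (2.5 equiv), MeCN / aq. pH 7 buffer, rt
Reagents that add atoms: water, O
Why: Nitroxyl-catalysed oxidation takes the neopentyl primary alcohol through the aldehyde hydrate to the acid and leaves the tertiary alcohol, the silyl ether and the alkenes alone.

**Step 10**
Reactants: 14
Product: 15 methyl (4S,5S,9R,10S,13R)-16-(tert-butyldimethylsilyloxy)-13-hydroxy-ent-labda-8(17),14-dien-18-oate
Conditions: MeI (3 equiv), K2CO3, DMF, rt
Reagents that add atoms: iodomethane, CI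
Why: SN2 O-methylation of the carboxylate avoids acyl substitution at the hindered quaternary C4 and does not alkylate the tertiary alcohol.

**Step 11**
Reactants: 15
Product: 16 methyl (4S,5S,9R,10S,13R)-13,16-dihydroxy-ent-labda-8(17),14-dien-18-oate (target)
Conditions: TBAF (1.5 equiv), THF, 0 °C → rt
Reagents that add atoms: none
Why: Fluoride-induced desilylation frees the primary C16 alcohol without touching the hindered methyl ester or the alkenes.

**Compound list**
1 | (2E,6E)-farnesyl bromide, (2E,6E)-1-bromo-3,7,11-trimethyldodeca-2,6,10-triene | CC(C)=CCC/C(C)=C/CC/C(C)=C/CBr | starting material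
2 | methallyl alcohol, 2-methylprop-2-en-1-ol | CC(=C)CO | starting material
3 | dilithiated methallyl alcohol (C,O-dianion of 2) | [Li+].[Li+].[CH2-]C(=C)C[O-] | intermediate
4 | (5E,9E)-6,10,14-trimethyl-2-methylidenepentadeca-5,9,13-trien-1-ol | CC(C)=CCC/C(C)=C/CC/C(C)=C/CCC(=C)CO | intermediate
5 | [(2S)-2-[(3E,7E)-4,8,12-trimethyltrideca-3,7,11-trienyl]oxiran-2-yl]methanol | OC[C@@]1(CC/C=C(\C)CC/C=C(\C)CCC=C(C)C)CO1 | intermediate
6 | tert-butyldimethylsilyl ether of 5 (same spatial arrangement, 2R by CIP) | CC(C)(C)[Si](C)(C)OC[C@@]1(CC/C=C(\C)CC/C=C(\C)CCC=C(C)C)CO1 | intermediate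
7 | (2R,5E,9E)-1-(tert-butyldimethylsilyloxy)-2-ethenyl-6,10,14-trimethylpentadeca-5,9,13-trien-2-ol | C=C[C@@](O)(CO[Si](C)(C)C(C)(C)C)CC/C=C(\C)CC/C=C(\C)CCC=C(C)C | intermediate
8 | (2E,6E,10E,14R)-15-(tert-butyldimethylsilyloxy)-14-ethenyl-2,6,10-trimethylpentadeca-2,6,10-triene-1,14-diol | C=C[C@@](O)(CO[Si](C)(C)C(C)(C)C)CC/C=C(\C)CC/C=C(\C)CC/C=C(\C)CO | intermediate
9 | (2R,3R)-2,3-epoxide of 8, [(2R,3R)-3-[(3E,7E,11R)-12-(tert-butyldimethylsilyloxy)-11-ethenyl-11-hydroxy-3,7-dimethyldodeca-3,7-dienyl]-2-methyloxiran-2-yl]methanol | C=C[C@@](O)(CO[Si](C)(C)C(C)(C)C)CC/C=C(\C)CC/C=C(\C)CC[C@H]1O[C@]1(C)CO | intermediate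
10 | (3R,4S,5S,9R,10S,13R)-16-(tert-butyldimethylsilyloxy)-ent-labda-8(17),14-diene-3,13,18-triol (trans-decalin, 3-OH equatorial, C18 = equatorial CH2OH trans to C20) | C=C[C@@](O)(CO[Si](C)(C)C(C)(C)C)CC[C@@H]1C(=C)CC[C@H]2[C@@]1(C)CC[C@@H](O)[C@]2(C)CO | intermediate
11 | cyclic 3,18-thionocarbonate of 10 | C=C[C@@](O)(CO[Si](C)(C)C(C)(C)C)CC[C@@H]1C(=C)CC[C@H]2[C@@]1(C)CC[C@H]3OC(=S)OC[C@]23C | intermediate
12 | O-(C18) S-tributylstannyl thiocarbonate of 13 | C=C[C@@](O)(CO[Si](C)(C)C(C)(C)C)CC[C@@H]1C(=C)CC[C@H]2[C@@]1(C)CCC[C@]2(C)COC(=O)S[Sn](CCCC)(CCCC)CCCC | intermediate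
13 | (4S,5S,9R,10S,13R)-16-(tert-butyldimethylsilyloxy)-ent-labda-8(17),14-diene-13,18-diol | C=C[C@@](O)(CO[Si](C)(C)C(C)(C)C)CC[C@@H]1C(=C)CC[C@H]2[C@@]1(C)CCC[C@]2(C)CO | intermediate
14 | (4S,5S,9R,10S,13R)-16-(tert-butyldimethylsilyloxy)-13-hydroxy-ent-labda-8(17),14-dien-18-oic acid | C=C[C@@](O)(CO[Si](C)(C)C(C)(C)C)CC[C@@H]1C(=C)CC[C@H]2[C@@]1(C)CCC[C@]2(C)C(=O)O | intermediate
15 | methyl ester of 14 | C=C[C@@](O)(CO[Si](C)(C)C(C)(C)C)CC[C@@H]1C(=C)CC[C@H]2[C@@]1(C)CCC[C@]2(C)C(=O)OC | intermediate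
16 | methyl (4S,5S,9R,10S,13R)-13,16-dihydroxy-ent-labda-8(17),14-dien-18-oate | C=C[C@@](O)(CO)CC[C@@H]1C(=C)CC[C@H]2[C@@]1(C)CCC[C@]2(C)C(=O)OC | target

**Step count:** 11 steps (steps 2 and 8 are one-pot pairs). **Longest linear sequence:** 11 steps from 1.

**Steps most likely to fail and their fallbacks**

Step 6 (Ti(III) bicyclisation). The risks are a low C4 ratio (CH2OH against CH3 on a freely rotating radical), Ti-mediated deoxygenation of the epoxy alcohol before ring closure, and the usual 35–45 % ceiling. The fallback sets out from 9, replaces the radical cascade by a polar one that transfers chirality from C4 itself, and comes back at 13, so steps 6–8 are bypassed. LiAlH4 (THF, 0 °C) delivers hydride to C3 and gives the tertiary/primary diol (2S,6E,10E,14R)-15-(tert-butyldimethylsilyloxy)-14-ethenyl-2,6,10-trimethylpentadeca-6,10-diene-1,2,14-triol F1. Mitsunobu cyclodehydration (PPh3, DIAD, PhMe) closes it with retention at C4 to the (S)-2-methyl-2-alkyloxirane F2. Ac2O/DMAP/Et3N masks the C13 hydroxyl as the tertiary acetate F3 so that it cannot trap the C8 cation. MeAlCl2 (CH2Cl2, −78 °C) then triggers a cation–olefin bicyclisation in which C5 attacks C4 anti to the departing oxygen; inversion gives the (4S) centre of 13, and the fold with CH2O–Al equatorial gives the cyclised acetate F4. K2CO3/MeOH removes the acetate to reach 13. The price is cationic termination, so the 8(17)-alkene has to be separated from its 7-ene isomer on AgNO3–silica.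

Step 4 (SeO2 oxidation). The risks are incomplete site selectivity between three trisubstituted alkenes and over-oxidation to the enal, so about 40 % is realistic. The fallback sets out from 7, cuts the prenyl end off and rebuilds it, and comes back at 8. NBS in aqueous THF (van Tamelen terminal selectivity) gives the terminal bromohydrin F5, and K2CO3/MeOH closes it to the terminal epoxide F6. HIO4 in THF/Et2O cleaves F6 to the trisnor aldehyde F7. Wittig reaction with Ph3P=C(CH3)CO2Et gives the (E)-2-methyl enoate ethyl ester F8, and DIBAL-H (CH2Cl2, −78 °C) reduces it to 8.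

Step 3 (ylide homologation). The epoxide CH2 is neopentyl-like and the reaction needs the ylide twice, so opening may stall or the base may attack elsewhere. The fallback sets out from 6, separates C–C bond formation from alkene formation, and comes back at 7. PhSeCH2Li (from (PhSe)2CH2 and n-BuLi, THF, −78 °C) opens the epoxide at CH2 to the γ-hydroxy selenide F9. H2O2/pyridine oxidises it to the selenoxide F10, which undergoes syn-elimination at rt to the vinyl carbinol 7.

**Further compounds**
F1 | step 6 | (2S,6E,10E,14R)-15-(tert-butyldimethylsilyloxy)-14-ethenyl-2,6,10-trimethylpentadeca-6,10-diene-1,2,14-triol | C=C[C@@](O)(CO[Si](C)(C)C(C)(C)C)CC/C=C(\C)CC/C=C(\C)CCC[C@](C)(O)CO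
F2 | step 6 | (S)-2-methyl-2-alkyloxirane from F1 (C4–O–C18 epoxide) | C=C[C@@](O)(CO[Si](C)(C)C(C)(C)C)CC/C=C(\C)CC/C=C(\C)CCC[C@@]1(C)CO1
F3 | step 6 | C13 acetate of F2 | C=C[C@@](OC(C)=O)(CO[Si](C)(C)C(C)(C)C)CC/C=C(\C)CC/C=C(\C)CCC[C@@]1(C)CO1
F4 | step 6 | C13 acetate of 13 | C=C[C@@](OC(C)=O)(CO[Si](C)(C)C(C)(C)C)CC[C@@H]1C(=C)CC[C@H]2[C@@]1(C)CCC[C@]2(C)CO
F5 | step 4 | terminal bromohydrin of 7 (3-bromo-4-hydroxy, mixture at C3) | C=C[C@@](O)(CO[Si](C)(C)C(C)(C)C)CC/C=C(\C)CC/C=C(\C)CCC(Br)C(C)(C)O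
F6 | step 4 | terminal 3,4-epoxide of 7 (mixture at C3) | C=C[C@@](O)(CO[Si](C)(C)C(C)(C)C)CC/C=C(\C)CC/C=C(\C)CCC1OC1(C)C
F7 | step 4 | trisnor aldehyde (C3 aldehyde) | C=C[C@@](O)(CO[Si](C)(C)C(C)(C)C)CC/C=C(\C)CC/C=C(\C)CCC=O
F8 | step 4 | ethyl (2E,6E,10E,14R)-15-(tert-butyldimethylsilyloxy)-14-ethenyl-14-hydroxy-2,6,10-trimethylpentadeca-2,6,10-trienoate | C=C[C@@](O)(CO[Si](C)(C)C(C)(C)C)CC/C=C(\C)CC/C=C(\C)CC/C=C(\C)C(=O)OCC
F9 | step 3 | γ-hydroxy phenyl selenide from 6 | O[C@](CC[Se]c1ccccc1)(CO[Si](C)(C)C(C)(C)C)CC/C=C(\C)CC/C=C(\C)CCC=C(C)C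
F10 | step 3 | selenoxide of F9 | O[C@](CC[Se](=O)c1ccccc1)(CO[Si](C)(C)C(C)(C)C)CC/C=C(\C)CC/C=C(\C)CCC=C(C)C
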